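- I decide to watch one quantity when this flask is repeated: the working lifetime τ, the hours at the starting rate r that give the Z found at 3.4 h. Here r is the mean rate of Z formation up to the second reading of a run, at 0.46 h.

| flask | J | L | Q | time |
|---|---|---|---|---|
| south-west | 0.800 M | 0.960 M | 0.0640 M |  |
| east | 1.20 M | 0.960 M | 0.0640 M |  |
| south-east | 0.800 M | 1.40 M | 0.0640 M |  |
| south | 0.800 M | 0.960 M | 0.0320 M |  |
| north-east | 1.60 M | 0.480 M | 0.0640 M | 3.4 h |

| run | time / h | [Z] / M |
|---|---|---|
| south-west run | 0.15 | 0.0255 |
| south-west run | 0.46 | 0.0619 |
| south-west run | 0.88 | 0.1103 |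
| south-west run | 1.4 | 0.1445 |
| south-west run | 2.0 | 0.1761 |
| south-west run | 2.7 | 0.1874 |
| south-west run | 3.4 | 0.1968 |
| east run | 0.15 | 0.0248 |
| east run | 0.46 | 0.0684 |
| east run | 0.88 | 0.1240 |
| east run | 1.4 | 0.1725 |
| east run | 2.0 | 0.2101 |
| east run | 2.7 | 0.2359 |
| east run | 3.4 | 0.2482 |
| south-east run | 0.15 | 0.0294 |
| south-east run | 0.46 | 0.0812 |
| south-east run | 0.88 | 0.1484 |
| south-east run | 1.4 | 0.2030 |
| south-east run | 2.0 | 0.2335 |
| south-east run | 2.7 | 0.2518 |
| south-east run | 3.4 | 0.2539 |
| south run | 0.15 | 0.0105 |
| south run | 0.46 | 0.0349 |
| south run | 0.88 | 0.0589 |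
| south run | 1.4 | 0.0823 |
| south run | 2.0 | 0.1036 |
| south run | 2.7 | 0.1171 |
| south run | 3.4 | 0.1218 |

(each reading ± 0.002 M)

- Overall: J + L -> Z, with Q as catalyst.
- Constant volume, constant temperature.
- Readings of a species count what is bound in complexes too.
- An order is taken over about fifteen percent of the charge, up and down.

1. apparent order in [J] of the starting rate, round the charge of the south-west run (the rate where two percent of its J have turned into Z) (one fixed amount of Z, the same in the runs compared)
2. apparent order in [Q] of the starting rate, round the charge of the south-west run (the rate where two percent of its J have turned into Z)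
3. Z in the north-east run at 3.4 h, as a share of the J charged

- In the south-west run I read r = 0.135 M/h and Z = 0.1968 M at 3.4 h, so the working lifetime, that Z over r, is τ = 1.46 h, and 3.4 h holds 2.33 lifetimes. Its rate over the last interval, 0.0134 M/h, is lower than r.
- First I take the main step by itself, J + L -> Z at a steady rate. The east and south-east runs read r = 0.149 M/h and r = 0.177 M/h, which against the south-west r give me orders of 0.246 in J and 0.719 in L. So I put the north-east r at 0.0969 M/h. Held for 3.4 h, that makes 0.330 M, or 20.6% of its J, which is less than its L charge.
- Next I add the stop, using the south-west τ. North-east Z drops to 0.142 M, or 8.86% of its J.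
- Then comes the rest. The east run has τ = 1.67 h, longer than south-west on a larger J charge. Carrying that power of J to the north-east charge gives τ = 1.83 h, and I assume L leaves τ unchanged.
- My north-east figure is therefore 0.178 M, or 11.1% of its J. That Z takes 37.0% of the L charged, and L is the limiting reagent there, smaller than the J charge.
- The forecast gives 10% for the north-east run (range 8.5% to 12%), order 0.3 in J and 1 in Q, on the view that “Z levels off well short of the charge, so the catalyst is dying”. My J order is lower than its value, and my north-east share is higher.
- The flask gives 9.77% of the north-east J, with orders 0.25 in J and 0.99 in Q; the forecast's J order stands too high by a factor 1.18.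

    Q + J ⇌ QJ, settled at all times (3.960 /M)
    QJ + L ⇌ QJL, settled at all times (0.3460 /M)
    QJL → Z + Q (12.13 /h)
    J → Ju (0.8676 /h)
    2 Q → 2 Ze (10.73 /M/h)

- The step J -> Ju has a lifetime of 1.15 h. The north-east Z of 0.156 M over my starting rate makes τ = 1.61 h. The south-east run has the south-west J and Q charges, so its r of 0.177 M/h times the south-west τ gives 0.258 M at 3.4 h, and its reading there is 0.2539 M.

Readings and results were generated by integration for an exercise; the scatter is artificial.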